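The south-west run, charged with 2 mM of free catalyst, comes to rest with 86.3 % of its substrate left, and the north-west run, with 8 mM, rests with 59.0 % left.

| flask | substrate | partner | free catalyst | remark | time |
|---|---|---|---|---|---|
| south-west | 0.80 M | 1.44 M | 2 mM | run made earlier |  |
| north-west | 0.80 M | 1.44 M | 8 mM | run made earlier |  |
| flask | 0.80 M | 1.44 M | 4.0 mM |  | 15 d |

| run | time / d | substrate / % | target / % |
|---|---|---|---|
| south-west | 1.25 | 91 | 8 |
| south-west | 2.50 | 87 | 14 |
| south-west | 5.00 | 86 | 14 |
| south-west | 10.0 | 88 | 16 |
| south-west | 20.0 | 85 | 10 |
| north-west | 4.00 | 58 | 41 |
| north-west | 8.00 | 59 | 37 |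
| north-west | 10.0 | 60 | 38 |
| north-west | 15.0 | 59 | 41 |
| north-west | 20.0 | 59 | 39 |

(scatter of a reading: 1.5 percentage points)

1. at 15 d, what has stopped the reaction, if anything has (the partner has run out first / forward and back rates have come level / no working catalyst is left / it is still moving / all of the substrate has reacted)
2. conversion of substrate at 15 d
3. amount of target at 15 d, in percent of the substrate charged
4. amount of target if the flask were left three thousand times as long, in percent of the substrate charged

- the numbers in the tables scatter by 1.5 percentage points (one standard deviation)
- the reaction counts as stopped when no species that holds the substrate changes by six tenths of a point or more over the second half of the time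

I write the rate of conversion as a product of three things: the catalyst charged, the fraction of substrate left, and a slowing that falls to nothing on a clock these readings do not name. The first south-west reading, scaled to this flask's catalyst, gives a start of

r = 0.144 d⁻¹

Summed over a whole run, that product turns into a rule I can read from both resting points:

south-west: 0.0735 mM⁻¹
north-west: 0.0660 mM⁻¹
mean: 0.0697 mM⁻¹

This is the stopping budget: the natural logarithm of charged over remaining substrate, per unit of catalyst charged. For this flask it gives

logarithm = 0.279, conversion = 24.3 %

Substrate left slows the rate by a factor of 0.757 by the end. The accumulated slowing is worth 1.94 d at the starting rate, which is shorter than the 15 d asked, so I expect rest. Assuming target equals conversion, I expect it unchanged by longer waiting.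

The forecast gives 24.5 % conversion, 24.5 % target and 24.5 % after the long wait. It names a stopper where I name none: no working catalyst is left, in its words “So the catalyst is dying”.

The flask gives 23.8 % conversion, 23.6 % target and 23.6 % after the long wait.

partner → decomposed reagent (k = 7.80 × 10⁻⁴ min⁻¹); substrate + free catalyst ⇌ catalyst intermediate A (K = 0.740 L mol⁻¹, k = 0.750 L mol⁻¹ min⁻¹); catalyst intermediate B ⇌ catalyst intermediate C (K = 1.60, k = 1.80 min⁻¹); partner + catalyst intermediate A → catalyst intermediate B (k = 0.0910 L mol⁻¹ min⁻¹); catalyst intermediate C → free catalyst + target (k = 27.0 min⁻¹) The stop is that the partner has run out first: in this flask it stands at 0 % of its own charge against 76 % of substrate, while the catalyst stands 68.9 % free and 31.1 % as catalyst intermediate A. The flask's budget reads 0.0678 mM⁻¹, beside my 0.0697 mM⁻¹. On the neighbouring flask with 0.016 M of free catalyst, my budget gives 67.2 %. That flask reaches 59.9 %, a budget of 0.0571 mM⁻¹, with 0.964 M of decomposed reagent against 1.25 M here.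

(All runs were generated by integration with made-up constants, and the scatter is random.)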